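**Assumption:** the target is treated as the drawn enol tautomer of the acyl triketone (tautomers count as one compound), and commercial natural (R)-(−)-linalool is taken as enantiopure enough to carry the absolute configuration. The route is a paper design: no step has been run, and the stereochemical outcomes of steps 3 and 4 are predictions from transition-state models.

## Retrosynthetic overview

1. The two prenyl groups on C-5 of ring A come off last (double C-alkylation of a vinylogous acid), so the oxygenation before it meets no competing trisubstituted alkene.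
2. The tertiary hydroperoxide goes back to the 6',7'-alkene (Markovnikov Co/O2/silane hydroperoxidation).
3. The spiro cyclohexene and the cyclopentane are cut together by an intramolecular Diels–Alder reaction: the diene is the o-quinone methide of ring A extended by the enal alkene, the dienophile is the linalool vinyl group, and the diene is released by retro-6π opening of a 2H-chromene.
4. The chromene comes from Knoevenagel/oxa-6π union of para-O-silylated phloroacetophenone with (E)-8-oxolinalool, one oxidation away from (R)-linalool, the only purchased stereocentre.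
5. Ring order: benzene ring (bought) → pyran (temporary) → cyclohexene and cyclopentane in one step.

## Route

Step 1
Reactants: 1 (R)-(−)-linalool
Product: 3 (2E,6R)-6-hydroxy-2,6-dimethylocta-2,7-dienal, via allylic alcohol 2 (not isolated)
Conditions: SeO2 (1.2 equiv), 1,4-dioxane, 80 °C
Reagents that add atoms: selenium dioxide, O=[Se]=O
Why: Riley allylic oxidation (ene reaction, then 2,3-sigmatropic shift of the allylseleninic acid) attacks only the E-methyl group of the trisubstituted alkene and carries the primary allylic alcohol on to the enal, while the vinyl carbinol has no allylic hydrogen and keeps its R centre untouched.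

Step 2
Reactants: 4 2,4,6-trihydroxyacetophenone
Product: 5 1-[4-(tert-butyldimethylsilyloxy)-2,6-dihydroxyphenyl]ethanone
Conditions: TBSCl (1.05 equiv), imidazole, DMF, 0 °C
Reagents that add atoms: tert-butyldimethylsilyl chloride, CC(C)(C)[Si](C)(C)Cl
Why: the para hydroxyl is the only one not held in a hydrogen bond to the acetyl group, so silylation (substitution at silicon) is selective for it and leaves the two chelated ortho hydroxyls free.

Step 3
Reactants: 3 (2E,6R)-6-hydroxy-2,6-dimethylocta-2,7-dienal; 5 1-[4-(tert-butyldimethylsilyloxy)-2,6-dihydroxyphenyl]ethanone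
Product: 8 (3'R,3a'S,5'R,7a'R)-spiro dienone (ring A = 2-acetyl-3-hydroxy-5-silyloxycyclohexa-2,4-dienone; trans-fused 6',7'-ene), via chromene 6 (not isolated), via quinone methide 7 (not isolated)
Conditions: ethylenediammonium diacetate (20 mol %), xylenes, 130 °C, −H2O; then BHT (cat.), 0.01 M, 195 °C, sealed tube
Reagents that add atoms: none
Why: Knoevenagel condensation and oxa-6π electrocyclisation give chromene 6 (epimers at the pyran carbon, which is irrelevant), its thermal retro-6π opening returns quinone methide 7 only with the E-dienyl chain syn to the carbonyl next to the acetyl-bearing carbon because the other ortho oxygen is silylated, and the intramolecular Diels–Alder reaction of this diene with the vinyl group through the tether-exo transition state (carbinol OH inside, methyl anti to the forming bond, inside carbonyl ending equatorial) gives the trans-fused hydrindane and sets C-3a' (S), C-7a' (R) and the spiro centre (R) under control of the linalool centre.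

Step 4
Reactants: 8 (3'R,3a'S,5'R,7a'R)-spiro dienone
Product: 10 (3'R,3a'S,5'R,7'R,7a'R)-hydroperoxy spiro dienol, via silyl peroxide 9 (not isolated)
Conditions: Co(acac)2 (20 mol %), O2 (1 atm), Et3SiH (3 equiv), 1,2-dichloroethane, rt; then HF·pyridine, THF, 0 °C
Reagents that add atoms: dioxygen, O=O; triethylsilane, CC[SiH](CC)CC (its silyl group is carried only by 9)
Why: Isayama–Mukaiyama hydroperoxysilylation (hydrogen-atom transfer from a cobalt hydride to the only isolated C=C gives the tertiary C-7' radical, which is captured by O2 and silylated) is Markovnikov, O2 adds from the equatorial side away from the axial ring-A carbon on the spiro centre so that the methyl becomes axial (7'R), and HF·pyridine then cleaves the Si–OO bond and the silyl enol ether without touching the O–O bond.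

Step 5
Reactants: 10 (3'R,3a'S,5'R,7'R,7a'R)-hydroperoxy spiro dienol; 11 prenyl bromide (2.3 equiv)
Product: 12 target CNP0149131.2
Conditions: NaOMe (3.0 equiv), MeOH, −10 to 0 °C; then aq citric acid
Reagents that add atoms: none
Why: base-mediated double C-prenylation (enolate SN2) of the vinylogous acid can only take place at C-5, the one ring CH left between two oxygen-bearing carbons, methanol favours C- over O-alkylation, no stereocentre is made or touched, and with three equivalents of base the much less acidic tertiary hydroperoxide stays largely protonated.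

## Compound list

1 | (R)-(−)-linalool, (3R)-3,7-dimethylocta-1,6-dien-3-ol | C=C[C@](C)(O)CCC=C(C)C | starting material
2 | (2E,6R)-2,6-dimethylocta-2,7-diene-1,6-diol (8-hydroxylinalool) | OC/C(C)=C/CC[C@@](C)(O)C=C | intermediate
3 | (2E,6R)-6-hydroxy-2,6-dimethylocta-2,7-dienal (8-oxolinalool) | O=C/C(C)=C/CC[C@@](C)(O)C=C | intermediate
4 | 2,4,6-trihydroxyacetophenone | CC(=O)c1c(O)cc(O)cc1O | starting material
5 | 1-[4-(tert-butyldimethylsilyloxy)-2,6-dihydroxyphenyl]ethanone | CC(=O)c1c(O)cc(O[Si](C)(C)C(C)(C)C)cc1O | intermediate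
6 | 1-{5-(tert-butyldimethylsilyloxy)-7-hydroxy-2-[(3R)-3-hydroxy-3-methylpent-4-en-1-yl]-3-methyl-2H-chromen-8-yl}ethanone, both C-2 epimers | CC(=O)c1c(O)cc(O[Si](C)(C)C(C)(C)C)c2c1OC(CC[C@@](C)(O)C=C)C(C)=C2 | intermediate
7 | (6Z)-2-acetyl-5-(tert-butyldimethylsilyloxy)-3-hydroxy-6-[(2E,6R)-6-hydroxy-2,6-dimethylocta-2,7-dienylidene]cyclohexa-2,4-dien-1-one | CC(=O)C1=C(O)C=C(O[Si](C)(C)C(C)(C)C)/C(=C/C(C)=C/CC[C@@](C)(O)C=C)C1=O | intermediate
8 | (3'R,3a'S,5'R,7a'R)-3-acetyl-6-(tert-butyldimethylsilyloxy)-3',4-dihydroxy-3',7'-dimethyl-1',2',3',3a',4',7a'-hexahydrospiro[cyclohexane-1,5'-indene]-3,5-dien-2-one (ring-fusion hydrogens trans; 3'-OH cis to C-4') | CC(=O)C1=C(O)C=C(O[Si](C)(C)C(C)(C)C)[C@]2(C[C@H]3[C@@H](CC[C@@]3(C)O)C(C)=C2)C1=O | intermediate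
9 | 7'-(triethylsilylperoxy) derivative of saturated 8, (3'R,3a'S,5'R,7'R,7a'R), 7'-methyl axial and cis to the silyloxy-bearing ring-A carbon | CC(=O)C1=C(O)C=C(O[Si](C)(C)C(C)(C)C)[C@]2(C[C@H]3[C@@H](CC[C@@]3(C)O)[C@](C)(OO[Si](CC)(CC)CC)C2)C1=O | intermediate
10 | (3'R,3a'S,5'R,7'R,7a'R)-3-acetyl-7'-hydroperoxy-3',4,6-trihydroxy-3',7'-dimethyloctahydrospiro[cyclohexane-1,5'-indene]-3,5-dien-2-one | CC(=O)C1=C(O)C=C(O)[C@]2(C[C@H]3[C@@H](CC[C@@]3(C)O)[C@](C)(OO)C2)C1=O | intermediate
11 | prenyl bromide, 1-bromo-3-methylbut-2-ene | CC(C)=CCBr | starting material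
12 | (3'R,3a'S,5'R,7'R,7a'R)-3-acetyl-7'-hydroperoxy-3',4-dihydroxy-3',7'-dimethyl-5,5-bis(3-methylbut-2-en-1-yl)octahydrospiro[cyclohex-3-ene-1,5'-indene]-2,6-dione | CC(=O)C1=C(O)C(CC=C(C)C)(CC=C(C)C)C(=O)[C@]2(C[C@H]3[C@@H](CC[C@@]3(C)O)[C@](C)(OO)C2)C1=O | target

## Step count and risks

Total step count: 5. Longest linear sequence: 4 steps (1 → 3 → 8 → 10 → 12, or 4 → 5 → 8 → 10 → 12).

Steps most likely to fail:

**Step 3 (most uncertain).** The Diels–Alder reaction dearomatises ring A. The chromene opening is uphill, the diene terminus is fully substituted, and I know of no direct precedent for an all-carbon cycloaddition of such a quinone methide. The trans ring fusion and the facial selectivity are predictions.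
Fallback: set out from chromene 6, isolated by stopping at 130 °C. NCS (2.1 equiv, MeCN, 0 °C) chlorinates the free ring position twice and gives the non-aromatic dichloro pyranone F1 with loss of the silyl group. Its pyran opens without any aromaticity penalty, and the CCl2 group steers the same carbonyl inside, so heating (toluene, 140 °C) gives dichloro spiro trione F2. Zn/AcOH removes both chlorines to give spiro dienol F3. F3 is taken through the conditions of step 4 (triethylsilyl peroxide F4, then HF·pyridine) and comes back to the route at 10.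

**Step 4.** The alkene is hindered, the electron-rich dienol ring may be attacked by peroxyl radicals, and the selectivity at C-7' is only predicted.
Fallback: set out from 8. Co(acac)2, t-BuOOH, Et3SiH and TsBr under argon give the Markovnikov tertiary bromide F5 (radical capture by a bromine donor in place of O2). AgO2CCF3 with anhydrous H2O2 in Et2O (silver-assisted substitution, equatorial attack on the cation) gives silyl-protected hydroperoxide F6. HF·pyridine removes the silyl enol ether and returns to the route at 10.

**Step 5.** The free hydroperoxide may be O-prenylated, and some enol O-alkylation is likely.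
Fallback: set out from 10. 2-Methoxypropene with PPTS masks the hydroperoxide as 2-methoxyprop-2-yl peroxyketal F6-type compound F7 (any enol ketal formed at the same time is cleaved again by methoxide). NaOMe and prenyl bromide 11 then give diprenylated peroxyketal F8. AcOH/H2O/THF releases the hydroperoxide and the sequence arrives at 12.

## Further compounds

F1 | step 3 | 8-acetyl-6,6-dichloro-7-hydroxy-2-[(3R)-3-hydroxy-3-methylpent-4-en-1-yl]-3-methyl-2H-chromen-5(6H)-one, both C-2 epimers | CC(=O)C1=C(O)C(Cl)(Cl)C(=O)C2=C1OC(CC[C@@](C)(O)C=C)C(C)=C2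
F2 | step 3 | 5,5-dichloro spiro trione, ring system and configuration as in 8 with C-5 of ring A as CCl2 and C-6 as ketone | CC(=O)C1=C(O)C(Cl)(Cl)C(=O)[C@]2(C[C@H]3[C@@H](CC[C@@]3(C)O)C(C)=C2)C1=O
F3 | step 3 | desilylated 8, (3'R,3a'S,5'R,7a'R)-3-acetyl-3',4,6-trihydroxy-3',7'-dimethyl-hexahydrospiro[cyclohexane-1,5'-indene]-3,5-dien-2-one | CC(=O)C1=C(O)C=C(O)[C@]2(C[C@H]3[C@@H](CC[C@@]3(C)O)C(C)=C2)C1=O
F4 | step 3 | 7'-(triethylsilylperoxy) derivative of saturated F3, configuration as in 10 | CC(=O)C1=C(O)C=C(O)[C@]2(C[C@H]3[C@@H](CC[C@@]3(C)O)[C@](C)(OO[Si](CC)(CC)CC)C2)C1=O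
F5 | step 4 | 7'-bromo-7'-methyl derivative of saturated 8, both C-7' epimers | CC(=O)C1=C(O)C=C(O[Si](C)(C)C(C)(C)C)[C@]2(C[C@H]3[C@@H](CC[C@@]3(C)O)C(C)(Br)C2)C1=O
F6 | step 4 | 6-O-tert-butyldimethylsilyl ether of 10 | CC(=O)C1=C(O)C=C(O[Si](C)(C)C(C)(C)C)[C@]2(C[C@H]3[C@@H](CC[C@@]3(C)O)[C@](C)(OO)C2)C1=O
F7 | step 5 | 2-methoxyprop-2-yl peroxyketal of 10 | CC(=O)C1=C(O)C=C(O)[C@]2(C[C@H]3[C@@H](CC[C@@]3(C)O)[C@](C)(OOC(C)(C)OC)C2)C1=O
F8 | step 5 | 2-methoxyprop-2-yl peroxyketal of 12 | CC(=O)C1=C(O)C(CC=C(C)C)(CC=C(C)C)C(=O)[C@]2(C[C@H]3[C@@H](CC[C@@]3(C)O)[C@](C)(OOC(C)(C)OC)C2)C1=O
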